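**Remark:** the sense of induction of a BINOL-derived phosphoric acid in this ring closure cannot be assigned in advance. The acid is to be used as the enantiomer that delivers the (2R)-flavan, which a first run will identify. "Prenyl" means 3-methylbut-2-en-1-yl and "allyl" means prop-2-en-1-yl throughout.

## Structural features

The target is a flavan: benzene ring A and dihydropyran ring C form a 7-hydroxychroman whose C2 carries the aryl ring B. Ring B is substituted at every position except C6'. C1' is bonded to C2, C2' bears a prenyl chain, C3' a free hydroxyl, and O4'/C5' are bridged by a 2,2-dimethyl-2H-pyran (ring D). C2 is the only stereocentre; the line notation gives priorities O1 > C1' > C3 > H and the R configuration, and no neighbouring stereocentre is available for relay. No error was found in the structures; the two changes made to the precursor design are explained in the next section. The fragile elements are the prenyl olefin and the cis styrenic C3=C4 olefin of ring D (no hydrogenation or hydrogenolysis), the 3'-hydroxyl beside the prenyl group (closes to a chroman in strong acid), and the electron-rich phenols. The real difficulty is to set a lone benzylic ether stereocentre next to an ortho-substituted aryl group and then to keep it, because a flavan with a free 4'-hydroxyl can reopen at O1–C2. The key step uses exactly this feature: O4' is para to C1', so while O4' is unsubstituted C2 can be made planar as the terminus of a ring B para-quinone methide and recaptured by the ring A oxygen O1 under control of a chiral acid.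

## Logic of the disconnections

**25 from 24.** The two O–allyl bonds at O3' and O7 are cut last. Allyl ethers were chosen because they survive hydroxide, hydride, dilute acid and heat up to about 140 °C, and leave under neutral zerovalent-palladium conditions that touch neither olefin nor the ortho-prenylphenol. The demand on the forward step is that the cyclic tertiary allylic ether of ring D is not ionised.

**24 from 21, and 21 from 19 and 20.** Ring D is cut at C5'–C4 (pyran numbering) and then at O4'–C. O4' has to be free for the key step, so ring D must come afterwards. Capping O4' by a cold alkylation, rather than a hot Lewis-acid annulation with an enal, closes the only channel by which C2 could racemise (ring opening driven by the free para-oxygen). The demand is a propargyl ether rearrangement that runs well below the temperature at which the allyl ethers rearrange. C3' is blocked, so only C5' can accept the new bond.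

**19 from 17 (key disconnection).** O1–C2 is cut. This removes ring C and the stereocentre in one operation and leads to an acyclic racemic carbinol, so no enantiopure intermediate is needed earlier. The demand is a catalyst that controls the face of a planar methide carbon and outruns uncatalysed closure. Two changes to the obvious precursor make this safer:
- O7 carries an allyl ether, not a silyl ether, because an aryl silyl ether would not survive the hydroxide-mediated condensation used earlier.
- O3' is also capped as an allyl ether, so that no catechol and no ortho-prenylphenol is exposed to acid or air.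

**17 from 16, and 16 from 15.** The carbinol C–H bond is cut (ketone reduction), then the two methoxymethyl ethers on O4' and on the ring A oxygen. The acetals must be removed at the ketone stage. The same acid acting on the carbinol would ionise it and close ring C without control. The demand is an acid treatment mild enough for the prenyl olefin and a neutral work-up of 17.

**15 from 13, and 13 from 8 and 11.** The C3–C4 single bond is traced back to the enone olefin and the enone to its two halves across the Cα=Cβ bond. This splits the skeleton into two aromatic pieces of similar size joined by a robust condensation. The demand is a 1,4-reduction that leaves three isolated olefins and the aryl ketone alone.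

**8 from 7, 7 from 5, 5 from 2 and 4, 2 from 1, 4 from 3.** The O3–allyl bond is cut, then the C2–prenyl bond by a retro-[3,3] shift to the tertiary allyl ether, then the O3–C bond of that ether, then the O4 acetal. O4 is blocked first because it is the more acidic oxygen, which leaves O3 as the only site for the ether and C2 as the only free ortho carbon for the shift. The demand is branched-selective O-allylation and a rearrangement onto a carbon flanked by the acetyl group.

**11 from 10, 10 from 9.** The two ring A ethers are cut in reverse order of acidity. The 4-hydroxyl of 9 is alkylated selectively because the 2-hydroxyl is tied up in a hydrogen bond to the aldehyde.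

## Other disconnections considered

**Alternative 1:** C2–C1' and C3–C4 are cut around a two-carbon vinyl unit.
- Forward step: halogen–lithium exchange on the ring B bromide A1 and addition to the vinylboronate A2 give a boron ate complex. Ni(cod)2 with a chiral 1,2-diamine then couples it with the benzyl bromide A3 by 1,2-aryl shift and reductive elimination to give the boronate A4. Oxidation to the alcohol A5, closure onto the aryl chloride to A7 and acid removal of two acetals must follow.
- In favour: three fragments are joined in one step; stereocontrol is independent of ring B electronics; ring D is present from the start. No intermediate carries a free 4'-hydroxyl beside the benzylic ether, so on configurational stability of intermediates this plan is better than the chosen one.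
- Against: the migrating aryl group is ortho-substituted by prenyl; benzylic bromides tend to homocouple or alkylate the ate complex directly; no ring closes. The subsequent aryl chloride etherification of a secondary benzylic alcohol invites β-hydride elimination, and the final acid step acts beside the ortho-prenylphenol.
- Comparison: convergence is better. Step count after the key step is equal (three). Overall length is not shorter, because A1 needs its own regiocontrolled synthesis. The mechanism does not use the para-oxygen at all.

**Alternative 2:** O1–C8a is cut.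
- Forward step: the (R)-bromo alcohol A6 cyclises with Pd(OAc)2, a bulky biaryl di-tert-butylphosphine and Cs2CO3 to A7, with retention at C2.
- In favour: the stereocentre would come from an asymmetric reduction of an aryl ketone, one of the most predictable methods. On predictability of absolute configuration this plan is better than the chosen one. The C2–O bond is never broken, and ring D can be in place early.
- Against: secondary benzylic alkoxides on palladium can lose β-hydride and return the ketone; the carbinol is hindered by the ortho-prenyl group; the end-game again needs acid to remove acetals next to the prenyl group.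
- Comparison: one ring and one bond are formed, equal to the chosen key step. Two steps (reduction, closure) do what the chosen step does in one, and the plan is not enantioconvergent. Total length is about equal.

**Alternative 3:** O1–C2 and C3–C4 are cut together.
- Forward step: a chiral Brønsted acid dehydrates the hydroxymethylphenol A8 to the ortho-quinone methide A9, which adds across the vinyl group of the styrene A10 to give the bis(silyl) ether A11.
- In favour: two bonds, ring C and the stereocentre arise in one step from two fragments, so on bond economy this plan is better than the chosen one. The fluoride end-game is at least equal in mildness. The regiochemistry (aryl on C2) is inherent.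
- Against: A9 is unsubstituted at its methide carbon, oligomerises readily and offers the catalyst little to hold. A10 has no hydrogen-bond donor, is twisted by the ortho-prenyl group, and carries two further electron-rich olefins (ring D and prenyl) that can compete as dienophiles.
- Comparison: it is the most convergent of the four plans, but its enantiocontrol rests on a single contact to a fleeting diene. The chosen plan binds both reacting ends within one molecule.

Key step: step 12

## Route

Step 1
Reactants: 1 3,4-dihydroxyacetophenone
Product: 2 1-[3-hydroxy-4-(methoxymethoxy)phenyl]ethanone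
Conditions: MOMCl (1.05 equiv), K2CO3 (1.1 equiv), acetone, 0 °C → rt
Reagents that add atoms: chloromethyl methyl ether (MOMCl), COCCl
Why: The 4-hydroxyl para to the acetyl group is the more acidic phenol, so limiting base and electrophile should alkylate it selectively (Williamson-type acetal formation).

Step 2
Reactants: 3 2-methylbut-3-en-2-ol
Product: 4 isobutyl 2-methylbut-3-en-2-yl carbonate
Conditions: n-BuLi, THF, −78 → 0 °C; then ClCO2i-Bu, 0 °C → rt
Reagents that add atoms: isobutyl chloroformate, CC(C)COC(=O)Cl
Why: Acylation of the lithium alkoxide is the reliable way to a tertiary allylic carbonate.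

Step 3
Reactants: 2 1-[3-hydroxy-4-(methoxymethoxy)phenyl]ethanone; 4 isobutyl 2-methylbut-3-en-2-yl carbonate
Product: 5 1-[4-(methoxymethoxy)-3-(2-methylbut-3-en-2-yloxy)phenyl]ethanone
Conditions: Pd(PPh3)4 (2 mol %), 4 Å MS, THF, 0 °C → rt, stopped at full conversion
Reagents that add atoms: none
Why: Tsuji–Trost O-allylation: decarboxylative ionisation of 4 gives the 1,1-dimethyl-π-allyl complex and an alkoxide base, and the phenoxide attacks the more substituted terminus under kinetic control to give the tertiary ether.

Step 4
Reactants: 5 1-[4-(methoxymethoxy)-3-(2-methylbut-3-en-2-yloxy)phenyl]ethanone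
Product: 7 1-[3-hydroxy-4-(methoxymethoxy)-2-prenylphenyl]ethanone, via cyclohexadienone 6 (not isolated)
Conditions: PhNEt2, 130 °C
Reagents that add atoms: none
Why: Aromatic Claisen rearrangement: C4 is blocked by the acetal, so the [3,3] shift can only deliver the allyl unit (now as prenyl) to C2, and enolisation of 6 restores the arene. The gem-dimethyl group lowers the barrier and the amine solvent suppresses acid-induced ionisation of the tertiary ether.

Step 5
Reactants: 7 1-[3-hydroxy-4-(methoxymethoxy)-2-prenylphenyl]ethanone
Product: 8 1-[3-(allyloxy)-4-(methoxymethoxy)-2-prenylphenyl]ethanone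
Conditions: allyl bromide, K2CO3, DMF, rt → 40 °C
Reagents that add atoms: allyl bromide, C=CCBr
Why: Williamson etherification; the small, reactive allyl bromide should alkylate the flanked phenoxide, and the ether removes the ortho-prenylphenol and the catechol from all later steps.

Step 6
Reactants: 9 2,4-dihydroxybenzaldehyde
Product: 10 4-(allyloxy)-2-hydroxybenzaldehyde
Conditions: allyl bromide (1.05 equiv), K2CO3 (1.0 equiv), acetone, rt → 50 °C
Reagents that add atoms: allyl bromide, C=CCBr
Why: Selective Williamson etherification: the 2-hydroxyl is hydrogen-bonded to the aldehyde, so the free and more acidic 4-hydroxyl reacts first.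

Step 7
Reactants: 10 4-(allyloxy)-2-hydroxybenzaldehyde
Product: 11 4-(allyloxy)-2-(methoxymethoxy)benzaldehyde
Conditions: MOMCl, i-Pr2NEt, CH2Cl2, 0 °C → reflux
Reagents that add atoms: chloromethyl methyl ether (MOMCl), COCCl
Why: Acetal protection of the chelated phenol gives an aldehyde without acidic protons for the condensation and the copper hydride step.

Step 8
Reactants: 8 1-[3-(allyloxy)-4-(methoxymethoxy)-2-prenylphenyl]ethanone; 11 4-(allyloxy)-2-(methoxymethoxy)benzaldehyde
Product: 13 (E)-1-[3-(allyloxy)-4-(methoxymethoxy)-2-prenylphenyl]-3-[4-(allyloxy)-2-(methoxymethoxy)phenyl]prop-2-en-1-one, via aldol adduct 12 (not isolated)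
Conditions: KOH (50 % aq.), EtOH, rt
Reagents that add atoms: none
Why: Claisen–Schmidt condensation: aldol addition and E1cB loss of water should give the E-enone. Acetal, allyl ether and prenyl groups are inert to hydroxide.

Step 9
Reactants: 13 (E)-enone
Product: 15 1-[3-(allyloxy)-4-(methoxymethoxy)-2-prenylphenyl]-3-[4-(allyloxy)-2-(methoxymethoxy)phenyl]propan-1-one, via silyl enol ether 14 (not isolated)
Conditions: [(Ph3P)CuH]6 (5 mol %), PhMe2SiH (1.5 equiv), PhMe, rt; then K2CO3, MeOH–H2O
Reagents that add atoms: none
Why: Copper hydride conjugate reduction: the hydride adds only to the enone β-carbon, isolated olefins are not hydrocuprated at room temperature, and the ketone stays masked as 14 until work-up, so over-reduction is excluded.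

Step 10
Reactants: 15 protected dihydrochalcone
Product: 16 1-[3-(allyloxy)-4-hydroxy-2-prenylphenyl]-3-[4-(allyloxy)-2-hydroxyphenyl]propan-1-one
Conditions: 3 M HCl (aq.), MeOH, 40 °C, stopped at full conversion
Reagents that add atoms: none
Why: Acid methanolysis of the two aryl methoxymethyl acetals. Allyl ethers are stable, no free hydroxyl flanks the prenyl group, and the ketone cannot ionise as the carbinol would.

Step 11
Reactants: 16 diphenol ketone
Product: 17 racemic 1-[3-(allyloxy)-4-hydroxy-2-prenylphenyl]-3-[4-(allyloxy)-2-hydroxyphenyl]propan-1-ol
Conditions: NaBH4 (excess), MeOH–THF, 0 °C; pH 7 phosphate buffer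
Reagents that add atoms: none
Why: Borohydride reduction of the aryl ketone. The racemate is what the next step needs, and a neutral work-up avoids premature ionisation of the para-hydroxybenzylic alcohol.

Step 12
Reactants: 17 racemic carbinol
Product: 19 (2R)-7-(allyloxy)-2-[3-(allyloxy)-4-hydroxy-2-prenylphenyl]chromane, via para-quinone methide 18 (not isolated)
Conditions: TRIP (5 mol %, enantiomer giving the (2R)-flavan), 4 Å MS, PhMe (0.02 M), 0 °C → rt
Reagents that add atoms: none
Why: The phosphoric acid (TRIP = 3,3'-bis(2,4,6-triisopropylphenyl)-1,1'-binaphthyl-2,2'-diyl hydrogen phosphate) protonates the carbinol hydroxyl of 17 and water leaves with the push of the free O4'–H, giving para-quinone methide 18 in which C2 is trigonal, so both enantiomers of 17 converge on one intermediate. The acid then acts bifunctionally: its P–OH hydrogen-bonds to the methide carbonyl (O4') and its P=O accepts the hydrogen bond of the ring A phenol, and within this complex O1 adds to C2 in an oxa-1,6-addition that rearomatises ring B. Ring C closes in the 6-exo-trig mode (O1, C8a, C4a, C4, C3, C2, with the C2=C1' bond exocyclic to the new ring). The closest known reaction type is the chiral phosphoric acid catalysed enantioselective 1,6-addition of nucleophiles to para-quinone methides generated in situ from para-hydroxybenzylic alcohols. The new stereocentre C2 is controlled by the catalyst alone, whose 3,3'-aryl groups shield one face of the methide carbon; the acid enantiomer is chosen so that the R product results. The step needs face selectivity, a catalysed closure faster than the uncatalysed one, and O- rather than C-attack: the 2'-prenyl group forces the side chain of 18 towards C6' so that a single methide geometry is presented, the nucleophilic carbons of ring A cannot reach C2 through a reasonable ring, and the allyl ether on O3' removes the phenol that could otherwise add to the prenyl olefin. Low temperature, high dilution and molecular sieves hold back background closure, oligomerisation and rehydration, and the reaction is stopped at full conversion because the product can ionise again.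

Step 13
Reactants: 19 (2R)-flavan phenol; 20 3-chloro-3-methylbut-1-yne
Product: 21 (2R)-7-(allyloxy)-2-[3-(allyloxy)-4-(2-methylbut-3-yn-2-yloxy)-2-prenylphenyl]chromane
Conditions: CuCl2·2H2O (0.5 mol %), DBU (1.3 equiv), MeCN, −5 → 0 °C
Reagents that add atoms: none
Why: Copper-catalysed O-propargylation of a phenol with a tertiary propargylic chloride, a reaction that tolerates ortho-substituted phenols. It caps O4' in the cold and so shuts off ring opening at O1–C2 before any heating.

Step 14
Reactants: 21 aryl propargyl ether
Product: 24 (2R)-7-(allyloxy)-2-[8-(allyloxy)-2,2-dimethyl-7-prenyl-2H-chromen-6-yl]chromane, via ortho-allenylphenol 22 (not isolated), via ortho-quinone methide 23 (not isolated)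
Conditions: o-xylene, 130 °C
Reagents that add atoms: none
Why: Aryl propargyl ether Claisen rearrangement to C5' (C3' is blocked), [1,5]-hydrogen shift and oxa-6π electrocyclisation form ring D. The gem-dimethyl propargyl ether should rearrange far below the temperature (about 200 °C) that simple aryl allyl ethers need, and C2 is not involved.

Step 15
Reactants: 24 bis(allyl) ether
Product: 25 (2R)-2-[8-hydroxy-2,2-dimethyl-7-prenyl-2H-chromen-6-yl]chroman-7-ol (target)
Conditions: Pd(PPh3)4 (5 mol %), morpholine (10 equiv), THF, rt
Reagents that add atoms: none
Why: Tsuji–Trost deallylation: zerovalent palladium ionises the unhindered primary aryl allyl ethers and morpholine traps the π-allyl complex. The C-prenyl group has no leaving group and the tertiary cyclic allylic ether of ring D is much slower to ionise.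

## Compound list

1 | 3,4-dihydroxyacetophenone | CC(=O)c1ccc(O)c(O)c1 | starting material
2 | 1-[3-hydroxy-4-(methoxymethoxy)phenyl]ethanone | CC(=O)c1ccc(OCOC)c(O)c1 | intermediate
3 | 2-methylbut-3-en-2-ol | C=CC(C)(C)O | starting material
4 | isobutyl 2-methylbut-3-en-2-yl carbonate | C=CC(C)(C)OC(=O)OCC(C)C | intermediate
5 | 1-[4-(methoxymethoxy)-3-(2-methylbut-3-en-2-yloxy)phenyl]ethanone | CC(=O)c1ccc(OCOC)c(OC(C)(C)C=C)c1 | intermediate
6 | racemic 5-acetyl-2-(methoxymethoxy)-6-prenylcyclohexa-2,4-dien-1-one | CC(=O)C1=CC=C(OCOC)C(=O)C1CC=C(C)C | intermediate (not isolated)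
7 | 1-[3-hydroxy-4-(methoxymethoxy)-2-prenylphenyl]ethanone | CC(=O)c1ccc(OCOC)c(O)c1CC=C(C)C | intermediate
8 | 1-[3-(allyloxy)-4-(methoxymethoxy)-2-prenylphenyl]ethanone | CC(=O)c1ccc(OCOC)c(OCC=C)c1CC=C(C)C | intermediate
9 | 2,4-dihydroxybenzaldehyde | O=Cc1ccc(O)cc1O | starting material
10 | 4-(allyloxy)-2-hydroxybenzaldehyde | O=Cc1ccc(OCC=C)cc1O | intermediate
11 | 4-(allyloxy)-2-(methoxymethoxy)benzaldehyde | O=Cc1ccc(OCC=C)cc1OCOC | intermediate
12 | racemic 1-[3-(allyloxy)-4-(methoxymethoxy)-2-prenylphenyl]-3-[4-(allyloxy)-2-(methoxymethoxy)phenyl]-3-hydroxypropan-1-one | CC(C)=CCc1c(C(=O)CC(O)c2ccc(OCC=C)cc2OCOC)ccc(OCOC)c1OCC=C | intermediate (not isolated)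
13 | (E)-1-[3-(allyloxy)-4-(methoxymethoxy)-2-prenylphenyl]-3-[4-(allyloxy)-2-(methoxymethoxy)phenyl]prop-2-en-1-one | CC(C)=CCc1c(C(=O)/C=C/c2ccc(OCC=C)cc2OCOC)ccc(OCOC)c1OCC=C | intermediate
14 | dimethyl(phenyl)silyl enol ether of 15 (enol ether geometry not defined) | CC(C)=CCc1c(C(O[Si](C)(C)c2ccccc2)=CCc2ccc(OCC=C)cc2OCOC)ccc(OCOC)c1OCC=C | intermediate (not isolated)
15 | 1-[3-(allyloxy)-4-(methoxymethoxy)-2-prenylphenyl]-3-[4-(allyloxy)-2-(methoxymethoxy)phenyl]propan-1-one | CC(C)=CCc1c(C(=O)CCc2ccc(OCC=C)cc2OCOC)ccc(OCOC)c1OCC=C | intermediate
16 | 1-[3-(allyloxy)-4-hydroxy-2-prenylphenyl]-3-[4-(allyloxy)-2-hydroxyphenyl]propan-1-one | CC(C)=CCc1c(C(=O)CCc2ccc(OCC=C)cc2O)ccc(O)c1OCC=C | intermediate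
17 | racemic 1-[3-(allyloxy)-4-hydroxy-2-prenylphenyl]-3-[4-(allyloxy)-2-hydroxyphenyl]propan-1-ol | CC(C)=CCc1c(C(O)CCc2ccc(OCC=C)cc2O)ccc(O)c1OCC=C | intermediate
18 | 2-(allyloxy)-4-{3-[4-(allyloxy)-2-hydroxyphenyl]propylidene}-3-prenylcyclohexa-2,5-dien-1-one, side chain on the C6' side (para-quinone methide) | CC(C)=CCC1=C(OCC=C)C(=O)C=C/C1=C\CCc1ccc(OCC=C)cc1O | intermediate (not isolated)
19 | (2R)-7-(allyloxy)-2-[3-(allyloxy)-4-hydroxy-2-prenylphenyl]chromane | CC(C)=CCc1c([C@H]2CCc3ccc(OCC=C)cc3O2)ccc(O)c1OCC=C | intermediate
20 | 3-chloro-3-methylbut-1-yne | C#CC(C)(C)Cl | starting material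
21 | (2R)-7-(allyloxy)-2-[3-(allyloxy)-4-(2-methylbut-3-yn-2-yloxy)-2-prenylphenyl]chromane | CC(C)=CCc1c([C@H]2CCc3ccc(OCC=C)cc3O2)ccc(OC(C)(C)C#C)c1OCC=C | intermediate
22 | (2R)-7-(allyloxy)-2-[3-(allyloxy)-4-hydroxy-5-(3-methylbuta-1,2-dien-1-yl)-2-prenylphenyl]chromane | CC(C)=CCc1c([C@H]2CCc3ccc(OCC=C)cc3O2)cc(C=C=C(C)C)c(O)c1OCC=C | intermediate (not isolated)
23 | 2-(allyloxy)-4-[(2R)-7-(allyloxy)chroman-2-yl]-6-(3-methylbut-2-en-1-ylidene)-3-prenylcyclohexa-2,4-dien-1-one (ortho-quinone methide) | CC(C)=CCC1=C(OCC=C)C(=O)C(=CC=C(C)C)C=C1[C@H]2CCc3ccc(OCC=C)cc3O2 | intermediate (not isolated)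
24 | (2R)-7-(allyloxy)-2-[8-(allyloxy)-2,2-dimethyl-7-prenyl-2H-chromen-6-yl]chromane | CC(C)=CCc1c([C@H]2CCc3ccc(OCC=C)cc3O2)cc2c(c1OCC=C)OC(C)(C)C=C2 | intermediate
25 | (2R)-2-[8-hydroxy-2,2-dimethyl-7-prenyl-2H-chromen-6-yl]-3,4-dihydro-2H-chromen-7-ol | CC(C)=CCc1c([C@H]2CCc3ccc(O)cc3O2)cc2c(c1O)OC(C)(C)C=C2 | target

## Step count and least certain steps

Total: 15 steps. Longest linear sequence: 12 steps (1, 3, 4, 5, 8, 9, 10, 11, 12, 13, 14, 15).

**Step 12 (key step).**
- What may go wrong: insufficient face selectivity at the methide carbon; tautomerisation of the alkyl-substituted methide to a para-hydroxystyrene by loss of a C3 proton; attack of the prenyl olefin on C2 (five-membered carbocycle); slow re-ionisation of the product that erodes enantiopurity. The cause is that the methide is held only by hydrogen bonds, and that the ring A phenoxide is a fair leaving group under the same acid.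
- Fallback (known chemistry, separates stereocontrol from ring closure), from 16 back to 19. The more acidic O4'–H is acylated selectively (PivCl, Et3N, CH2Cl2, −20 °C) to the ketone pivalate F1. Asymmetric transfer hydrogenation with RuCl[(S,S)-TsDPEN](p-cymene) in HCO2H/Et3N should give the (S)-carbinol pivalate F2. Mitsunobu closure (PPh3, DIAD, THF, 0 °C) with inversion gives the (2R)-flavan pivalate F3; the ester makes the ring less electron-rich, which keeps ionisation in check. K2CO3 in MeOH at 0 °C then returns 19.

**Step 13.**
- What may go wrong: incomplete alkylation of the flanked phenol, or partial loss of enantiopurity by phenoxide-driven opening of the O1–C2 bond while O4' is deprotonated. The cause is the same para relationship that the key step uses.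
- Fallback, from 19 directly to 24 (skipping 21): ortho-alkylation and electrocyclisation of the titanium phenoxide with 3-methylbut-2-enal and Ti(OEt)4 in toluene at reflux. This changes the ring D construction from O-alkylation and rearrangement to C-alkylation and condensation. It makes no new compound (F0), but it exposes 19 to a hot Lewis acid, which is why it is second choice.

**Step 4.**
- What may go wrong: fragmentation of the tertiary allyl ether (loss of the C5 unit) or migration to C6 in place of the shift to the hindered C2 next to the acetyl group.
- Fallback, from 2 back to 7 (this also bypasses step 3). Phenol 2 is O-allylated (allyl bromide, K2CO3) to the allyl ether F4. A normal aromatic Claisen rearrangement (PhNEt2, 190 °C), which cannot fragment, gives the 2-allylphenol F5. Cross-metathesis with 2-methylbut-2-ene (second-generation Grubbs catalyst, RuCl2(=CHPh)(PCy3)(H2IMes), CH2Cl2, 40 °C) converts allyl into prenyl and returns 7.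

**Step 15.**
- What may go wrong: incomplete cleavage at the hindered O3' ether, or competing ionisation of the allylic C–O bond of ring D by zerovalent palladium with ring opening.
- Fallback, from 24 back to 25. Both allyl ethers are isomerised with [Ir(cod)(PMePh2)2]PF6 (activated with H2, THF, rt) to the bis(prop-1-enyl) ether F6. The enol ethers are then hydrolysed with dilute HCl in acetone–water at room temperature, much milder than acetal cleavage, to give 25.

## Further compounds

F1 | step 12 | 2-(allyloxy)-4-{3-[4-(allyloxy)-2-hydroxyphenyl]propanoyl}-3-prenylphenyl pivalate | CC(C)=CCc1c(C(=O)CCc2ccc(OCC=C)cc2O)ccc(OC(=O)C(C)(C)C)c1OCC=C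
F2 | step 12 | 2-(allyloxy)-4-{(1S)-3-[4-(allyloxy)-2-hydroxyphenyl]-1-hydroxypropyl}-3-prenylphenyl pivalate | CC(C)=CCc1c([C@@H](O)CCc2ccc(OCC=C)cc2O)ccc(OC(=O)C(C)(C)C)c1OCC=C
F3 | step 12 | 2-(allyloxy)-4-[(2R)-7-(allyloxy)chroman-2-yl]-3-prenylphenyl pivalate | CC(C)=CCc1c([C@H]2CCc3ccc(OCC=C)cc3O2)ccc(OC(=O)C(C)(C)C)c1OCC=C
F0 | step 13 | none | none
F4 | step 4 | 1-[3-(allyloxy)-4-(methoxymethoxy)phenyl]ethanone | CC(=O)c1ccc(OCOC)c(OCC=C)c1
F5 | step 4 | 1-[2-allyl-3-hydroxy-4-(methoxymethoxy)phenyl]ethanone | CC(=O)c1ccc(OCOC)c(O)c1CC=C
F6 | step 15 | (2R)-2-[2,2-dimethyl-7-prenyl-8-(prop-1-enyloxy)-2H-chromen-6-yl]-7-(prop-1-enyloxy)chromane (enol ether geometry not defined) | CC(C)=CCc1c([C@H]2CCc3ccc(OC=CC)cc3O2)cc2c(c1OC=CC)OC(C)(C)C=C2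
A1 | alternative 1 | 6-bromo-8-(methoxymethoxy)-2,2-dimethyl-7-prenyl-2H-chromene | CC(C)=CCc1c(Br)cc2c(c1OCOC)OC(C)(C)C=C2
A2 | alternative 1 | 4,4,5,5-tetramethyl-2-vinyl-1,3,2-dioxaborolane | C=CB1OC(C)(C)C(C)(C)O1
A3 | alternative 1 | 1-(bromomethyl)-2-chloro-4-(methoxymethoxy)benzene | COCOc1ccc(CBr)c(Cl)c1
A4 | alternative 1 | (R)-2-{3-[2-chloro-4-(methoxymethoxy)phenyl]-1-[8-(methoxymethoxy)-2,2-dimethyl-7-prenyl-2H-chromen-6-yl]propyl}-4,4,5,5-tetramethyl-1,3,2-dioxaborolane | CC(C)=CCc1c([C@H](B3OC(C)(C)C(C)(C)O3)CCc3ccc(OCOC)cc3Cl)cc2c(c1OCOC)OC(C)(C)C=C2
A5 | alternative 1 | (1R)-3-[2-chloro-4-(methoxymethoxy)phenyl]-1-[8-(methoxymethoxy)-2,2-dimethyl-7-prenyl-2H-chromen-6-yl]propan-1-ol | CC(C)=CCc1c([C@H](O)CCc3ccc(OCOC)cc3Cl)cc2c(c1OCOC)OC(C)(C)C=C2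
A6 | alternative 2 | (1R)-3-[2-bromo-4-(methoxymethoxy)phenyl]-1-[8-(methoxymethoxy)-2,2-dimethyl-7-prenyl-2H-chromen-6-yl]propan-1-ol | CC(C)=CCc1c([C@H](O)CCc3ccc(OCOC)cc3Br)cc2c(c1OCOC)OC(C)(C)C=C2
A7 | alternative 2 | (2R)-7-(methoxymethoxy)-2-[8-(methoxymethoxy)-2,2-dimethyl-7-prenyl-2H-chromen-6-yl]chromane | CC(C)=CCc1c([C@H]2CCc3ccc(OCOC)cc3O2)cc2c(c1OCOC)OC(C)(C)C=C2
A8 | alternative 3 | 5-(tert-butyldimethylsilyloxy)-2-(hydroxymethyl)phenol | OCc1ccc(O[Si](C)(C)C(C)(C)C)cc1O
A9 | alternative 3 | 3-(tert-butyldimethylsilyloxy)-6-methylidenecyclohexa-2,4-dien-1-one | C=C1C=CC(O[Si](C)(C)C(C)(C)C)=CC1=O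
A10 | alternative 3 | tert-butyl[(2,2-dimethyl-7-prenyl-6-vinyl-2H-chromen-8-yl)oxy]dimethylsilane | CC(C)=CCc1c(C=C)cc2c(c1O[Si](C)(C)C(C)(C)C)OC(C)(C)C=C2
A11 | alternative 3 | (2R)-7-(tert-butyldimethylsilyloxy)-2-[8-(tert-butyldimethylsilyloxy)-2,2-dimethyl-7-prenyl-2H-chromen-6-yl]chromane | CC(C)=CCc1c([C@H]2CCc3ccc(O[Si](C)(C)C(C)(C)C)cc3O2)cc2c(c1O[Si](C)(C)C(C)(C)C)OC(C)(C)C=C2
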